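**Retrosynthetic overview**

1. The strategy rests on the guaiacyl ring (4-hydroxy-3-methoxyphenyl): its six carbons carry only OH, an ortho OMe and, para to OH, a single carbon substituent (the CH2 on lactone C4). This is the pattern of a 4-substituted 2-methoxycyclohex-2-enone.
2. Last operations: methoxymethyl (MOM) removal and dehydrogenative aromatisation of that cyclohexenone. Key disconnection: cyclohexenone ⇒ lactone-bearing propanal + 1-methoxybut-3-en-2-one (Michael bond from the aldehyde α-carbon to the vinyl terminus; aldol-condensation bond from the MeO-bearing carbon to the aldehyde carbon).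
3. The propanal ⇒ an allyl group (hydroboration, oxidation); the E-arylidene ⇒ aldol addition/elimination of (R)-4-allyloxolan-2-one with MOM-protected syringaldehyde.
4. (R)-4-Allyloxolan-2-one ⇒ (R)-epichlorohydrin + diethyl malonate (cyclopropane-fused lactone, vinyl cuprate opening, decarboxylation).
5. Ring order: lactone ring in step 1 (the syringyl ring is bought), the carbocycle in step 11, made aromatic in step 12.

Key step: step 11

Remark: Ar = 3,5-dimethoxy-4-(methoxymethoxy)phenyl. The target is read as 4R, 3E (ylidene aryl trans to the lactone carbonyl). Commercial (R)-epichlorohydrin of high enantiomeric purity is taken as the only source of chirality.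

**Route**

Step 1
Reactants: 1 (R)-epichlorohydrin; 2 diethyl malonate
Product: 3 ethyl (1S,5R)-2-oxo-3-oxabicyclo[3.1.0]hexane-1-carboxylate
Conditions: NaOEt (1.05 equiv), EtOH, 0 °C → reflux
Reagents that add atoms: none
Why: Tandem alkylation/cyclopropanation/lactonisation: the malonate opens the oxirane at its CH2 terminus, the alkoxide displaces chloride to give a transposed epoxide, and the malonate carbanion opens this at the stereogenic carbon (3-exo-tet, inversion) before lactonisation, so the ring-fusion CH comes from (R)-epichlorohydrin and the quaternary carbon follows from the obligatory cis fusion.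

Step 2
Reactants: 3 ethyl (1S,5R)-2-oxo-3-oxabicyclo[3.1.0]hexane-1-carboxylate
Product: 4 ethyl (4R)-2-oxo-4-(prop-2-en-1-yl)oxolane-3-carboxylate (C3 epimers)
Conditions: CH2=CHMgBr (1.4 equiv), CuI (15 mol%), THF, −40 → −20 °C; aq. NH4Cl
Reagents that add atoms: vinylmagnesium bromide, C=C[Mg]Br
Why: Copper-catalysed homoconjugate addition of the Grignard reagent to the doubly activated cyclopropane occurs at the unsubstituted CH2 with cleavage of the bond to the malonate-type carbon, so the five-membered lactone is kept and the stereogenic CH is not touched.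

Step 3
Reactants: 4 ethyl (4R)-2-oxo-4-(prop-2-en-1-yl)oxolane-3-carboxylate
Product: 5 (4R)-4-(prop-2-en-1-yl)oxolan-2-one
Conditions: LiCl, H2O (2 equiv), DMSO, 140 °C
Reagents that add atoms: none
Why: Krapcho dealkoxycarbonylation of the malonate-type ester removes the ester and the scrambled C3 centre, while the β-stereocentre cannot epimerise.

Step 4
Reactants: 6 syringaldehyde (4-hydroxy-3,5-dimethoxybenzaldehyde)
Product: 7 3,5-dimethoxy-4-(methoxymethoxy)benzaldehyde
Conditions: MOMCl, iPr2NEt, CH2Cl2, 0 °C → rt
Reagents that add atoms: chloromethyl methyl ether, COCCl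
Why: O-Alkylation of the phenol (Williamson-type acetal formation) masks the acidic, oxidation-prone syringyl OH for the enolate, amine and oxidation steps.

Step 5
Reactants: 5 (4R)-4-(prop-2-en-1-yl)oxolan-2-one; 7 3,5-dimethoxy-4-(methoxymethoxy)benzaldehyde
Product: 8 (4R)-3-[Ar(hydroxy)methyl]-4-(prop-2-en-1-yl)oxolan-2-one (diastereomer mixture)
Conditions: LiN(iPr)2 (1.1 equiv), THF, −78 °C; then 7; aq. NH4Cl
Reagents that add atoms: none
Why: Aldol addition of the lithium lactone enolate to the aldehyde, with attack anti to the allyl group; the two new stereocentres (C3 and the carbinol) need no control because both are removed in step 6.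

Step 6
Reactants: 8 (4R)-3-[Ar(hydroxy)methyl]-4-(prop-2-en-1-yl)oxolan-2-one
Product: 10 (3E,4R)-3-(Ar-methylidene)-4-(prop-2-en-1-yl)oxolan-2-one, via mesylate 9 (not isolated)
Conditions: MsCl, Et3N, CH2Cl2, 0 °C; then DBU, rt
Reagents that add atoms: none
Why: Mesylation followed by E1cB elimination should give the thermodynamically preferred E-arylidene lactone (aryl anti to the lactone carbonyl), as is general for α-arylidene γ-lactones; short exposure to DBU at rt limits γ-deprotonation at C4.

Step 7
Reactants: 10 (3E,4R)-3-(Ar-methylidene)-4-(prop-2-en-1-yl)oxolan-2-one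
Product: 12 (3E,4R)-3-(Ar-methylidene)-4-(3-hydroxypropyl)oxolan-2-one, via B-alkyl-9-BBN adduct 11 (not isolated)
Conditions: 9-BBN (1.2 equiv), THF, 0 °C → rt; then NaBO3·4H2O, H2O, rt
Reagents that add atoms: sodium perborate tetrahydrate (NaBO3·4H2O), [Na+].[O-]OB=O
Why: Anti-Markovnikov hydroboration–oxidation: 9-BBN reacts with the monosubstituted alkene far faster than with the trisubstituted conjugated arylidene or the lactone carbonyl, and perborate oxidises the C–B bond without hydrolysing the lactone.

Step 8
Reactants: 12 (3E,4R)-3-(Ar-methylidene)-4-(3-hydroxypropyl)oxolan-2-one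
Product: 13 3-[(3R,4E)-4-(Ar-methylidene)-5-oxooxolan-3-yl]propanal
Conditions: Dess–Martin periodinane, CH2Cl2, rt
Reagents that add atoms: none
Why: Dess–Martin oxidation converts the primary alcohol into the aldehyde under near-neutral conditions, without over-oxidation and without touching the arylidene lactone or the aryl MOM ether.

Step 9
Reactants: 14 methoxyacetyl chloride
Product: 15 N,2-dimethoxy-N-methylacetamide
Conditions: MeNH(OMe)·HCl, Et3N (2.2 equiv), CH2Cl2, 0 °C → rt
Reagents that add atoms: N,O-dimethylhydroxylamine hydrochloride, CNOC.Cl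
Why: N-Acylation of the hydroxylamine by the acid chloride gives the Weinreb amide.

Step 10
Reactants: 15 N,2-dimethoxy-N-methylacetamide
Product: 16 1-methoxybut-3-en-2-one
Conditions: CH2=CHMgBr, THF, −78 → 0 °C; inverse quench into cold 2 M HCl; kept cold as an Et2O solution with a trace of BHT
Reagents that add atoms: vinylmagnesium bromide, C=C[Mg]Br
Why: Weinreb ketone synthesis: the chelated tetrahedral adduct prevents a second addition, and the acidic inverse quench protonates the released hydroxylamine before it can add to the vinyl ketone.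

Step 11
Reactants: 13 3-[(3R,4E)-4-(Ar-methylidene)-5-oxooxolan-3-yl]propanal; 16 1-methoxybut-3-en-2-one
Product: 19 (3E,4R)-3-(Ar-methylidene)-4-[(3-methoxy-4-oxocyclohex-2-en-1-yl)methyl]oxolan-2-one (epimers at the new ring carbon), via ketoaldehyde 17 (not isolated), via hydroxyketone 18 (not isolated)
Conditions: 16 (1.5 equiv), (S)-α,α-diphenylprolinol trimethylsilyl ether (10 mol%), ethyl 3,4-dihydroxybenzoate (20 mol%), CH2Cl2, 0 °C → rt; then piperidine, AcOH (0.3 equiv each), toluene, 60 °C
Reagents that add atoms: none
Why: The prolinol ether converts 13 into its enamine, whose nucleophilic carbon (the aldehyde α-carbon) adds to the unsubstituted terminus of 16 (Michael addition, first C–C bond) to give 1,5-ketoaldehyde 17; piperidinium acetate then activates the aldehyde as an iminium ion and the ketone as its enol or enamine, so that the MeO-bearing α-carbon attacks the aldehyde carbon (second C–C bond) and 18 loses water into conjugation. The closest known reaction type is the amine-mediated Robinson annulation (Stork enamine or organocatalytic) of α-unbranched aldehydes with alkyl vinyl ketones to 4-substituted cyclohex-2-enones. The one new ring closes by a 6-(enolexo)-exo-trig aldol addition followed by dehydration. The new sp3 ring carbon forms without control as a mixture of epimers, which is harmless because it becomes an arene carbon in step 12, and the lactone stereocentre is not involved. The regiochemistry is secured because the other ketone α-carbon or the aldehyde α-carbon could only close four-membered rings, which fixes the C=O/OMe/side-chain 1,2,4-pattern. The chemoselectivity is secured because the trisubstituted arylidene lactone is a far poorer acceptor than the vinyl ketone and intramolecular enamine attack on it would be a disfavoured 5-endo-trig closure, while the bulky amine suppresses aldehyde self-condensation and does not open the lactone.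

Step 12
Reactants: 19 (3E,4R)-3-(Ar-methylidene)-4-[(3-methoxy-4-oxocyclohex-2-en-1-yl)methyl]oxolan-2-one
Product: 20 (3E,4R)-3-(Ar-methylidene)-4-[(4-hydroxy-3-methoxyphenyl)methyl]oxolan-2-one
Conditions: Pd(O2CCF3)2 (5 mol%), 2-(dimethylamino)pyridine (10 mol%), TsOH·H2O (20 mol%), O2 (1 atm), DMSO, 80 °C
Reagents that add atoms: none
Why: Aerobic dehydrogenation of a cyclohexenone to a phenol: divalent palladium forms the C6 enolate, β-hydride elimination gives the 2-methoxy-4-alkylcyclohexa-2,5-dienone, which tautomerises to the guaiacol, and O2 reoxidises zerovalent palladium; the epimeric ring carbon is erased.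

Step 13
Reactants: 20 (3E,4R)-3-(Ar-methylidene)-4-[(4-hydroxy-3-methoxyphenyl)methyl]oxolan-2-one
Product: 21 (3E,4R)-4-[(4-hydroxy-3-methoxyphenyl)methyl]-3-[(4-hydroxy-3,5-dimethoxyphenyl)methylidene]oxolan-2-one (CNP0351244.1)
Conditions: HCl (3 M in MeOH), THF, 40 °C
Reagents that add atoms: none
Why: Acid-catalysed transacetalisation cleaves the aryl MOM ether (to dimethoxymethane), while the aryl methyl ethers, the lactone, the E-arylidene and the non-enolisable stereocentre are stable to dilute methanolic acid.

**Compound list**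

1 | (R)-epichlorohydrin | ClC[C@H]1CO1 | starting material
2 | diethyl malonate | CCOC(=O)CC(=O)OCC | starting material
3 | ethyl (1S,5R)-2-oxo-3-oxabicyclo[3.1.0]hexane-1-carboxylate | O=C1OC[C@@H]2C[C@]12C(=O)OCC | intermediate
4 | ethyl (4R)-2-oxo-4-(prop-2-en-1-yl)oxolane-3-carboxylate, C3 epimers | C=CC[C@H]1COC(=O)C1C(=O)OCC | intermediate
5 | (4R)-4-(prop-2-en-1-yl)oxolan-2-one | C=CC[C@H]1COC(=O)C1 | intermediate
6 | syringaldehyde | COc1cc(C=O)cc(OC)c1O | starting material
7 | 3,5-dimethoxy-4-(methoxymethoxy)benzaldehyde | COCOc1c(OC)cc(C=O)cc1OC | intermediate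
8 | (4R)-3-{[3,5-dimethoxy-4-(methoxymethoxy)phenyl](hydroxy)methyl}-4-(prop-2-en-1-yl)oxolan-2-one, diastereomer mixture | C=CC[C@H]1COC(=O)C1C(O)c1cc(OC)c(OCOC)c(OC)c1 | intermediate
9 | methanesulfonate of 8 | C=CC[C@H]1COC(=O)C1C(OS(C)(=O)=O)c1cc(OC)c(OCOC)c(OC)c1 | intermediate (not isolated)
10 | (3E,4R)-3-{[3,5-dimethoxy-4-(methoxymethoxy)phenyl]methylidene}-4-(prop-2-en-1-yl)oxolan-2-one | C=CC[C@H]1COC(=O)/C1=C/c1cc(OC)c(OCOC)c(OC)c1 | intermediate
11 | 9-{3-[(3R,4E)-4-(arylmethylidene)-5-oxooxolan-3-yl]propyl}-9-borabicyclo[3.3.1]nonane | B1(CCC[C@H]2COC(=O)/C2=C/c2cc(OC)c(OCOC)c(OC)c2)C2CCCC1CCC2 | intermediate (not isolated)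
12 | (3E,4R)-3-{[3,5-dimethoxy-4-(methoxymethoxy)phenyl]methylidene}-4-(3-hydroxypropyl)oxolan-2-one | OCCC[C@H]1COC(=O)/C1=C/c1cc(OC)c(OCOC)c(OC)c1 | intermediate
13 | 3-[(3R,4E)-4-{[3,5-dimethoxy-4-(methoxymethoxy)phenyl]methylidene}-5-oxooxolan-3-yl]propanal | O=CCC[C@H]1COC(=O)/C1=C/c1cc(OC)c(OCOC)c(OC)c1 | intermediate
14 | methoxyacetyl chloride | COCC(=O)Cl | starting material
15 | N,2-dimethoxy-N-methylacetamide | COCC(=O)N(C)OC | intermediate
16 | 1-methoxybut-3-en-2-one | COCC(=O)C=C | intermediate
17 | 2-{[(3R,4E)-4-(arylmethylidene)-5-oxooxolan-3-yl]methyl}-6-methoxy-5-oxohexanal, C2 epimers | O=CC(CCC(=O)COC)C[C@H]1COC(=O)/C1=C/c1cc(OC)c(OCOC)c(OC)c1 | intermediate (not isolated)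
18 | (3E,4R)-3-(arylmethylidene)-4-[(2-hydroxy-3-methoxy-4-oxocyclohexyl)methyl]oxolan-2-one, diastereomer mixture | COC1C(O)C(C[C@H]2COC(=O)/C2=C/c2cc(OC)c(OCOC)c(OC)c2)CCC1=O | intermediate (not isolated)
19 | (3E,4R)-3-{[3,5-dimethoxy-4-(methoxymethoxy)phenyl]methylidene}-4-[(3-methoxy-4-oxocyclohex-2-en-1-yl)methyl]oxolan-2-one, epimers at the ring CH | COC1=CC(C[C@H]2COC(=O)/C2=C/c2cc(OC)c(OCOC)c(OC)c2)CCC1=O | intermediate
20 | (3E,4R)-3-{[3,5-dimethoxy-4-(methoxymethoxy)phenyl]methylidene}-4-[(4-hydroxy-3-methoxyphenyl)methyl]oxolan-2-one | COc1cc(C[C@H]2COC(=O)/C2=C/c2cc(OC)c(OCOC)c(OC)c2)ccc1O | intermediate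
21 | (3E,4R)-4-[(4-hydroxy-3-methoxyphenyl)methyl]-3-[(4-hydroxy-3,5-dimethoxyphenyl)methylidene]oxolan-2-one | COc1cc(C[C@H]2COC(=O)/C2=C/c2cc(OC)c(O)c(OC)c2)ccc1O | target

**Step count**

Total: 13 steps. Longest linear sequence: 10 steps (1, 2, 3, 5, 6, 7, 8, 11, 12, 13) from (R)-epichlorohydrin.

**Steps most likely to fail**

Step 11. The enamine Michael addition may be outrun by self-condensation of the aldehyde or by polymerisation of the alkoxy vinyl ketone, and the amine–acid stage may stall before ring closure and dehydration. The fallback sets out from 13 and separates the two bond formations with a different activation. TMSCl, NaI and Et3N in MeCN convert 13 into its trimethylsilyl enol ether F1. A Mukaiyama–Michael addition of this to 16 with catalytic Sc(OTf)3 in CH2Cl2 at −78 °C, followed by aqueous work-up, gives ketoaldehyde 17 as an isolated compound. Cyclodehydration of 17 with dibenzylammonium trifluoroacetate in toluene at 50 °C then rejoins the route at 19.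

Step 12. The dehydrogenation may be slow, a palladium hydride may move the exocyclic double bond into the lactone ring (which would erase the stereocentre), or the sulfonic acid additive may remove the MOM group too early. The fallback sets out from 19 and avoids palladium and acid. Kinetic deprotonation at C6 with LiN(SiMe3)2 in THF at −78 °C and trapping with PhSeCl gives α′-phenylselanyl ketone F2. H2O2 in CH2Cl2/pyridine at 0 °C oxidises it to selenoxide F3, whose syn-elimination gives cyclohexa-2,5-dienone F4. This is the keto tautomer of the phenol and should tautomerise directly, rejoining the route at 20.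

Step 6. The elimination may give an E/Z mixture, and prolonged base may deprotonate C4 and move the double bond into the ring, with loss of the stereocentre. The fallback sets out from 5 (replacing steps 5 and 6) and forms the alkene by olefination. LiN(iPr)2 and ClP(O)(OEt)2 give ketene acetal phosphate F5, and further LiN(iPr)2 induces the 1,3-phosphoryl shift from O to C to give α-phosphono lactone F6. Horner–Wadsworth–Emmons reaction of F6 with aldehyde 7 (NaH, THF, 0 °C → rt) should give the E-arylidene lactone, rejoining the route at 10.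

**Further compounds**

F1 | step 11 | trimethylsilyl enol ether of 13, E/Z mixture at the enol ether | C[Si](C)(C)OC=CC[C@H]1COC(=O)/C1=C/c1cc(OC)c(OCOC)c(OC)c1
F2 | step 12 | (3E,4R)-3-(arylmethylidene)-4-{[3-methoxy-4-oxo-5-(phenylselanyl)cyclohex-2-en-1-yl]methyl}oxolan-2-one | COC1=CC(C[C@H]2COC(=O)/C2=C/c2cc(OC)c(OCOC)c(OC)c2)CC([Se]c2ccccc2)C1=O
F3 | step 12 | selenoxide of F2 | COC1=CC(C[C@H]2COC(=O)/C2=C/c2cc(OC)c(OCOC)c(OC)c2)CC([Se](=O)c2ccccc2)C1=O
F4 | step 12 | (3E,4R)-3-(arylmethylidene)-4-[(3-methoxy-4-oxocyclohexa-2,5-dien-1-yl)methyl]oxolan-2-one | COC1=CC(C[C@H]2COC(=O)/C2=C/c2cc(OC)c(OCOC)c(OC)c2)C=CC1=O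
F5 | step 6 | diethyl (4R)-4-(prop-2-en-1-yl)-4,5-dihydrofuran-2-yl phosphate | C=CC[C@H]1COC(OP(=O)(OCC)OCC)=C1
F6 | step 6 | diethyl [(4S)-2-oxo-4-(prop-2-en-1-yl)oxolan-3-yl]phosphonate (same spatial arrangement at C4 as in 5; the descriptor changes because phosphorus outranks oxygen) | C=CC[C@H]1COC(=O)C1P(=O)(OCC)OCC
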